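**Numbering used throughout:** 1 2,4,6-trihydroxybenzophenone; 2 prenyl bromide; 3 C-prenylated benzophenone; 4 benzaldehyde; 5 sodium p-toluenesulfinate; 6 racemic benzylic sulfone; 7 4-nitrophenyl acetate; 8 ortho-quinone methide (not isolated); 9 target.

## Analysis of the target

- The target is a 3,4-dihydro-2H-chromen-2-one. Lactone ring B (O1, C2, C3, C4, C4a, C8a) is fused to benzene ring A (C4a to C8a). Ring A is a hexasubstituted phloroglucinol: O1 on C8a, prenyl on C8, OH on C7, benzoyl on C6, OH on C5, and C4 on C4a.
- The only stereocentre is C4 (R), a diaryl methine. Nothing in the molecule can relay chirality to it, so it needs absolute (catalyst) control. Once set it is robust: it has no acidic hydrogen and no retro-Michael pathway.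
- The constitution is as demanding as the configuration. The lactone must sit on the oxygen para to the benzoyl group and next to the prenyl group (O1), not on O5, which would give the 8-benzoyl-6-prenyl isomer. O1 and O5 are meta to each other and cannot both reach C2, so the two lactones interconvert only by ring opening with an outside nucleophile. The choice is therefore made kinetically, in the ring-closing event.
- Sensitive groups: the prenyl alkene (acid-promoted chroman formation with the neighbouring oxygen, peracids, hydrogenation), the aryl lactone (an activated ester), the electron-rich ring A, and the benzophenone carbonyl (hydride).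
- The feature the route uses: C4 is bonded to C4a, which is ortho to O1 (via C8a) and O5 (via C5) and para to O7. The ortho-quinone methide C4=C4a–C8a=O1 is therefore very easy to reach and is planar at C4. Any C4–X precursor, of either configuration, collapses into it. Ring B is the formal [4+2] adduct of this oxa-diene with a two-carbon enolate (C2–C3).
- The difficulty is to combine absolute control at an isolated benzhydrylic centre with the correct choice among three phenolic oxygens, on a fully substituted, acid- and oxidant-sensitive ring, in few steps and without protecting groups.

## Retrosynthetic reasoning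

**9 ⇒ 8 + 7 (C3–C4 and O1–C2).** Ring B is opened completely. This leaves the planar quinone methide 8, which carries every substituent of ring A, and the acetate donor 7 as the C2–C3 unit. The cut is made here because C4 is the one position where a stereocentre can be formed from an achiral, planar carbon that the ring itself stabilises. The forward step must deliver the enolate of 7, bound to a chiral carbene catalyst, to one face of C4, and then acylate the oxygen para to the benzoyl group. It forms the only stereocentre and the only heterocycle in one operation.

**8 ⇒ 6 (C4–S).** The quinone methide is not stored. It is released in the flask from the racemic sulfone 6 by 1,4-elimination. Because 8 is planar, a racemic precursor loses nothing: both enantiomers of 6 feed the same intermediate, so no asymmetric step is needed before the key step.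

**6 ⇒ 3 + 4 + 5 (C4–C4a and C4–S).** The benzhydrylic carbon is attached to the ring by a three-component, Mannich-type condensation of 3 with 4 and 5. Compound 3 has a single free ring position, flanked by two hydroxyls and para to the third, so the site of attack is not in question.

**3 ⇒ 1 + 2 (C8–CH2 of the prenyl group).** The prenyl group is put on first, by C-alkylation of the symmetrical triphenol 1 with 2. The two free ring carbons of 1 are equivalent, so one constitution results. Doing this first also means that no base-mediated alkylation has to be run on the finished lactone.

## Alternatives that were turned down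

**Alternative 1:** the textbook route, disconnecting C4–H after a Pechmann ring synthesis.
- Forward: condensation of the parent triphenol with a benzoylacetic ester would give 5,7-dihydroxy-4-phenylcoumarin A1. Friedel–Crafts benzoylation and C-prenylation would follow, and a copper hydride conjugate reduction of the fully substituted coumarin would set C4 last.
- Turned down: in 5,7-dihydroxycoumarins electrophiles are expected to go mainly to C8, so benzoylation of A1 should give chiefly 8-benzoyl-5,7-dihydroxy-4-phenylcoumarin A2. The 6-benzoyl-8-prenyl pattern would be the minor series and would need two separations. The stereo-defining step is only a functional group change at the end, run beside a reducible benzophenone. Asymmetric hydrogenation as a substitute would also touch the prenyl alkene.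

**Alternative 2:** the biomimetic [3+3], disconnecting C4–C4a and O1–C2.
- Forward: union of 3 with a cinnamoyl unit, either by Brønsted acid hydroarylation and lactonisation or by carbene catalysis through an α,β-unsaturated acyl azolium.
- Turned down: the acid version is racemic and threatens the prenyl group. Under acid the neutral, non-chelated hydroxyl ortho to the benzoyl group is the better nucleophile, so closure is expected to favour the regioisomeric lactone A4. In the carbene version the stereo-defining event is attack of the last, doubly flanked ring carbon of 3 on a hindered acceptor. The para-phenoxide competes by O-acylation to give the cinnamate A3. There is also no stereoconvergence and no gain in logic over the acid route, since the same bonds are formed.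

**Alternative 3:** single-atom insertion, disconnecting O1–C8a.
- Forward: Baeyer–Villiger oxidation of the indanone A5 would insert the lactone oxygen, so that O1 is never a phenol competing with O5.
- Turned down: the carbon that must migrate (C7a of A5) is meta to both hydroxyls and para to the benzoyl group, so CH2 migration to the isochromanone A6 should compete or dominate. The peracid would epoxidise the prenyl alkene. A5 also needs its own asymmetric synthesis and a ring closure at a deactivated position, so the precursor is harder to make than the target.

Key step: step 3

Assumption: the sense of induction of the aminoindanol-derived triazolium catalyst is assigned by analogy with azolium enolate oxa-Diels–Alder reactions; the (5aS,10bR) salt is written, and its equally available (5aR,10bS) antipode would be used should the analogy run the other way.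

## Route

Step 1
Reactants: 1 2,4,6-trihydroxybenzophenone; 2 prenyl bromide (1-bromo-3-methylbut-2-ene)
Product: 3 [2,4,6-trihydroxy-3-(3-methylbut-2-en-1-yl)phenyl](phenyl)methanone
Conditions: DBU (1.1 equiv), THF, 0 °C to rt
Reagents that add atoms: none
Why: C-alkylation of the delocalised acylphloroglucinol anion by an allylic bromide, a known reaction of this compound class; the two free ring carbons of 1 are equivalent, so mono-C-prenylation gives one constitution, and 2 is kept limiting to suppress a second alkylation.

Step 2
Reactants: 3 [2,4,6-trihydroxy-3-(3-methylbut-2-en-1-yl)phenyl](phenyl)methanone; 4 benzaldehyde; 5 sodium p-toluenesulfinate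
Product: 6 rac-{2,4,6-trihydroxy-3-(3-methylbut-2-en-1-yl)-5-[(4-methylbenzenesulfonyl)(phenyl)methyl]phenyl}(phenyl)methanone
Conditions: HCO2H, H2O/EtOH, rt
Reagents that add atoms: none
Why: three-component Mannich-type α-sulfonylbenzylation of a phenol (aldehyde, sulfinic acid, electron-rich arene), the standard entry to base-triggered ortho-quinone methide precursors; the single free ring carbon of 3 is the only site, and the racemic product is all that the next step needs.

Step 3
Reactants: 6 rac-{2,4,6-trihydroxy-3-(3-methylbut-2-en-1-yl)-5-[(4-methylbenzenesulfonyl)(phenyl)methyl]phenyl}(phenyl)methanone; 7 4-nitrophenyl acetate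
Product: 9 (4R)-6-benzoyl-5,7-dihydroxy-8-(3-methylbut-2-en-1-yl)-4-phenyl-3,4-dihydro-2H-chromen-2-one, via ortho-quinone methide 8 (not isolated)
Conditions: (5aS,10bR)-2-mesityl-5a,10b-dihydro-4H,6H-indeno[2,1-b][1,2,4]triazolo[4,3-d][1,4]oxazin-2-ium tetrafluoroborate (20 mol %), K2CO3 (2.2 equiv), 4 Å MS, THF, 0 °C to rt; AcOH quench
Reagents that add atoms: none
Why: Carbonate ionises the phenol para to the benzoyl group in either enantiomer of 6, and the phenoxide expels sulfinate by 1,4-elimination to give the planar quinone methide 8, so the configuration of 6 is erased and both enantiomers feed one intermediate. In parallel the carbene from the triazolium salt attacks the activated ester 7, releases 4-nitrophenoxide and, after deprotonation of the acetyl azolium, gives a chiral azolium enolate. The enolate CH2 adds to the exocyclic carbon of 8 (the future C4) and the resulting phenoxide is acylated by the acyl azolium, which frees the carbene; the closest known reaction type is the carbene-catalysed formal [4+2] annulation of azolium enolates with ortho-quinone methides generated in situ to give 4-aryl-3,4-dihydrocoumarins, combined with the known use of 4-nitrophenyl acetate as an acetate enolate source. Ring B is thus closed in the oxa-Diels–Alder sense, C3–C4 first by conjugate addition and O1–C2 second by a 6-exo-trig acyl substitution. C4 is the only new stereocentre and is controlled by the catalyst alone: the aminoindanol backbone blocks one face of the enolate and an endo arrangement, with the quinone methide oxygen over the azolium unit, decides which enantiotopic face of C4 is attacked, while the E and Z forms of 8 equilibrate through reversible sulfinate addition. The step needs face selectivity at C4 and site selectivity between the two oxygens that flank C4a; the second rests on acidity, because under carbonate buffered by 4-nitrophenol only the oxygen para to the benzoyl group is ionised (the ortho hydroxyls are held by hydrogen bonds to the ketone), and this phenoxide both forms 8 and accepts the acyl group. The prenyl alkene and the benzophenone are inert here, and the absence of strong acid avoids chroman formation and ionisation at C4.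

## Compound list

1 | 2,4,6-trihydroxybenzophenone | O=C(c1ccccc1)c1c(O)cc(O)cc1O | starting material
2 | prenyl bromide (1-bromo-3-methylbut-2-ene) | CC(C)=CCBr | starting material
3 | [2,4,6-trihydroxy-3-(3-methylbut-2-en-1-yl)phenyl](phenyl)methanone | CC(C)=CCc1c(O)cc(O)c(C(=O)c2ccccc2)c1O | intermediate
4 | benzaldehyde | O=Cc1ccccc1 | starting material
5 | sodium p-toluenesulfinate | Cc1ccc(cc1)S(=O)[O-].[Na+] | starting material
6 | rac-{2,4,6-trihydroxy-3-(3-methylbut-2-en-1-yl)-5-[(4-methylbenzenesulfonyl)(phenyl)methyl]phenyl}(phenyl)methanone | CC(C)=CCc1c(O)c(C(c2ccccc2)S(=O)(=O)c2ccc(C)cc2)c(O)c(C(=O)c2ccccc2)c1O | intermediate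
7 | 4-nitrophenyl acetate | CC(=O)Oc1ccc(cc1)[N+](=O)[O-] | starting material
8 | 4-benzoyl-6-benzylidene-3,5-dihydroxy-2-(3-methylbut-2-en-1-yl)cyclohexa-2,4-dien-1-one (ortho-quinone methide, one tautomer drawn) | CC(C)=CCC1=C(O)C(C(=O)c2ccccc2)=C(O)C(=Cc2ccccc2)C1=O | intermediate
9 | (4R)-6-benzoyl-5,7-dihydroxy-8-(3-methylbut-2-en-1-yl)-4-phenyl-3,4-dihydro-2H-chromen-2-one | CC(C)=CCc1c(O)c(C(=O)c2ccccc2)c(O)c2c1OC(=O)C[C@@H]2c1ccccc1 | target

## Step count and least certain steps

Total step count: 3. Longest linear sequence: 3 steps (1 → 3 → 6 → 9).

**Step 3 (key step).** Three processes may fail.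
- Face discrimination at C4 may be poor, because the free hydroxyls of the quinone methide can hydrogen-bond to the enolate in unselective geometries.
- The ring may close on the oxygen ortho to the benzoyl group, or the lactone may be shuttled there after reversible opening by the carbene or by 4-nitrophenoxide. This would give the 8-benzoyl-6-prenyl constitution.
- The para-phenoxide may be O-acetylated by 7, or the quinone methide may oligomerise, which would stall the annulation.

The fallback gives up the quinone methide and fixes the lactone oxygen and C4 in separate, known operations. It sets out from 1.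
- Esterification of the only non-chelated hydroxyl (para to the benzoyl group) with 3-phenylpropiolic acid (DIC, cat. DMAP, CH2Cl2) should give 4-benzoyl-3,5-dihydroxyphenyl 3-phenylprop-2-ynoate F1.
- Intramolecular 6-endo hydroarylation of the alkyne at either equivalent ortho carbon (Ph3PAuNTf2, ClCH2CH2Cl) should give 6-benzoyl-5,7-dihydroxy-4-phenyl-2H-chromen-2-one F2, with the ring oxygen fixed by the ester.
- C-prenylation of the one remaining ring CH with 2 (DBU, THF) should give 6-benzoyl-5,7-dihydroxy-8-(3-methylbut-2-en-1-yl)-4-phenyl-2H-chromen-2-one F3.
- Copper hydride conjugate reduction (Cu(OAc)2, the enantiomer of DTBM-SEGPHOS that delivers hydride to the face of C4 leading to R, excess (EtO)2MeSiH, t-BuOH, THF) would come back to the route at 9.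

**Step 2.** The sulfone of so electron-rich a ring may ionise during isolation (loss of sulfinate, then self-condensation of the quinone methide). The acidic medium may also promote cyclisation of the prenyl group onto a neighbouring hydroxyl.

The fallback makes the C4–C4a bond by acylation instead of hydroxyalkylation and uses the fact that C4 and the benzoyl carbon are both Ph–C units. It sets out from 1.
- Friedel–Crafts benzoylation (PhCOCl, AlCl3, PhNO2) should give (2,4,6-trihydroxy-1,3-phenylene)bis(phenylmethanone) F4.
- Prenylation with 2 at the only free ring carbon (DBU, THF) should give [2,4,6-trihydroxy-5-(3-methylbut-2-en-1-yl)-1,3-phenylene]bis(phenylmethanone) F5. Its two ketones are equivalent.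
- Reduction of one ketone (NaBH4, one hydride equivalent, THF/EtOH, low temperature) should give the carbinol rac-{2,4,6-trihydroxy-3-[hydroxy(phenyl)methyl]-5-(3-methylbut-2-en-1-yl)phenyl}(phenyl)methanone F6.
- F6 would be treated without purification with the sulfinic acid from 5 and HCO2H, which comes back to the route at 6.

**Step 1.** O-alkylation and over-alkylation (a second C-prenylation, or dearomatising geminal dialkylation) may consume the triphenol, because the ambident anion has several reactive sites.

The fallback replaces direct C-alkylation by O-alkylation and a sigmatropic shift. It sets out from 1.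
- Pd(PPh3)4-catalysed O-alkylation of the para hydroxyl with tert-butyl 2-methylbut-3-en-2-yl carbonate (THF, rt) should give {2,6-dihydroxy-4-[(2-methylbut-3-en-2-yl)oxy]phenyl}(phenyl)methanone F7.
- Aromatic Claisen rearrangement of F7 (toluene, 110 °C) moves the allyl unit to either equivalent ortho carbon with inversion to the prenyl form, and comes back to the route at 3.

## Further compounds

F1 | step 3 | 4-benzoyl-3,5-dihydroxyphenyl 3-phenylprop-2-ynoate | O=C(C#Cc1ccccc1)Oc1cc(O)c(C(=O)c2ccccc2)c(O)c1
F2 | step 3 | 6-benzoyl-5,7-dihydroxy-4-phenyl-2H-chromen-2-one | O=C1C=C(c2ccccc2)c2c(O)c(C(=O)c3ccccc3)c(O)cc2O1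
F3 | step 3 | 6-benzoyl-5,7-dihydroxy-8-(3-methylbut-2-en-1-yl)-4-phenyl-2H-chromen-2-one | CC(C)=CCc1c(O)c(C(=O)c2ccccc2)c(O)c2c1OC(=O)C=C2c1ccccc1
F4 | step 2 | (2,4,6-trihydroxy-1,3-phenylene)bis(phenylmethanone) | O=C(c1ccccc1)c1c(O)cc(O)c(C(=O)c2ccccc2)c1O
F5 | step 2 | [2,4,6-trihydroxy-5-(3-methylbut-2-en-1-yl)-1,3-phenylene]bis(phenylmethanone) | CC(C)=CCc1c(O)c(C(=O)c2ccccc2)c(O)c(C(=O)c2ccccc2)c1O
F6 | step 2 | rac-{2,4,6-trihydroxy-3-[hydroxy(phenyl)methyl]-5-(3-methylbut-2-en-1-yl)phenyl}(phenyl)methanone | CC(C)=CCc1c(O)c(C(O)c2ccccc2)c(O)c(C(=O)c2ccccc2)c1O
F7 | step 1 | {2,6-dihydroxy-4-[(2-methylbut-3-en-2-yl)oxy]phenyl}(phenyl)methanone | C=CC(C)(C)Oc1cc(O)c(C(=O)c2ccccc2)c(O)c1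
A1 | alternative 1 | 5,7-dihydroxy-4-phenyl-2H-chromen-2-one | O=C1C=C(c2ccccc2)c2c(O)cc(O)cc2O1
A2 | alternative 1 | 8-benzoyl-5,7-dihydroxy-4-phenyl-2H-chromen-2-one | O=C1C=C(c2ccccc2)c2c(O)cc(O)c(C(=O)c3ccccc3)c2O1
A3 | alternative 2 | 4-benzoyl-3,5-dihydroxy-2-(3-methylbut-2-en-1-yl)phenyl (E)-3-phenylprop-2-enoate | O=C(/C=C/c1ccccc1)Oc1cc(O)c(C(=O)c2ccccc2)c(O)c1CC=C(C)C
A4 | alternative 2 | 8-benzoyl-5,7-dihydroxy-6-(3-methylbut-2-en-1-yl)-4-phenyl-3,4-dihydro-2H-chromen-2-one | CC(C)=CCc1c(O)c(C(=O)c2ccccc2)c2OC(=O)CC(c3ccccc3)c2c1O
A5 | alternative 3 | (3R)-5-benzoyl-4,6-dihydroxy-7-(3-methylbut-2-en-1-yl)-3-phenyl-2,3-dihydro-1H-inden-1-one | CC(C)=CCc1c(O)c(C(=O)c2ccccc2)c(O)c2c1C(=O)C[C@@H]2c1ccccc1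
A6 | alternative 3 | 6-benzoyl-5,7-dihydroxy-8-(3-methylbut-2-en-1-yl)-4-phenyl-3,4-dihydro-1H-isochromen-1-one | CC(C)=CCc1c(O)c(C(=O)c2ccccc2)c(O)c2c1C(=O)OCC2c1ccccc1
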